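# Proposed synthesis of clavulolactone III by carbonylative ring assembly

## The problem

Atoms are numbered as in the prostanoids: C1 is the lactone carbonyl and C4 the lactone carbinol carbon. C5=C6 and C7=C8 form the diene, C8–C12 the five-membered ring (C9 ketone, C10=C11, C12 quaternary acetate), and C13–C20 the (Z)-oct-2-enyl chain. A synthesis must build a cross-conjugated cyclopentenone whose ring carbon C8 carries an exocyclic alkene, and must attach one chain at the quaternary carbon C12 and one at C7. The stereocentres C4 (R) and C12 (S) lie five bonds apart across a flat diene, so neither can control the other. C12 is the harder one, a fully substituted carbinol carbon whose three carbon neighbours (C8, C11, C13) are sterically alike. The hardest single element is the C7=C8 geometry: in the (7Z) isomer C6 lies on the side of the C9 carbonyl, and an alkene formed by elimination or under equilibrating conditions is expected to lean to (7E). The product is fragile: the dienone is a Michael acceptor that isomerises with light or nucleophiles, the tertiary acetate at C12 is doubly allylic, the lactone C4–O bond is allylic, and the skipped (Z)-alkene C14=C15 must not migrate. The feature that opens the problem is the ring itself: its carbonyl carbon C9 is bonded only to the sp2 carbons C10 and C8, and these belong to two two-carbon unsaturated arms (C10=C11 and C8=C7) that both hang from C12. The ring is therefore C12 plus two C2 arms plus one carbon monoxide, and the (7Z) relation (C9 and C6 cis on C7=C8) is what results when an acyl group and an alkenyl group add syn across a terminal alkyne C8≡C7.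

## Retrosynthesis

**Target 22 to iodo-enyne acetate 15, stannane 18 and carbon monoxide 19.** Three bonds are cut together: C9–C10 and C8–C9 (both to 19) and C6–C7. Cutting only C7=C8 leaves the geometry to an elimination. Cutting only C6–C7 needs a preformed (Z)-halomethylene cyclopentenone, which poses the same geometric question. The triple cut turns the ring ketone into 19 and lets a single syn addition across the alkyne of 15 fix (7Z). The precursor is far simpler: 15 is acyclic, has one stereocentre and no conjugated carbonyl, and 18 carries the other stereocentre. The forward reaction must run in a fixed order under neutral conditions: oxidative addition at C10–I, CO insertion, 5-exo-dig syn-acylpalladation, then Stille coupling with retention.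

**Stannane 18 to aldehyde 17 and lactone alcohol 16.** The C5=C6 bond is cut by an (E)-selective chromium-mediated stannyl olefination. C4 is bought with 16, which avoids an asymmetric step for a centre that no later step can influence. The forward sequence must only avoid epimerising the α-oxygenated aldehyde 17.

**Iodo-enyne acetate 15 to silyl-capped vinyl iodide 14 and iodoalkyne acetate 13.** No skeletal bond is cut. The ethynyl arm is uncovered from a silylalkyne, and the (Z)-iodovinyl arm comes from a 1-iodoalkyne by syn delivery of two hydrogens. Both arms at C12 are thus alkynes in 13, told apart by their caps (iodine and silicon). This avoids olefination of a hindered α-oxygenated aldehyde and introduces the iodide of the key step as an alkynyl iodide.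

**Iodoalkyne acetate 13 to epoxy chloride 10, epoxy alcohol 9 and dienynol 8.** The C10≡C11 alkyne is traced to the CH–CH2Cl unit of 10 by base-induced double elimination. This breaks the C–O bond at the CH carbon only and keeps the tertiary C12–O bond. C12 is set in 9 by Sharpless asymmetric epoxidation of 8. Here the reagent reads the allylic alcohol face, and the fixed alkene geometry of 8 translates this into the C12 configuration. A direct enantioselective addition to a ketone flanked by an alkynyl and a CH2 group would have to discriminate two groups of similar size. The forward sequence must also cap the new acetylide with iodine and the tertiary alkoxide with acetyl.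

**Dienynol 8 to vinyl iodide 6 and silylacetylene 7; 6 to enynol 4; 4 to bromide 2 and propargyl alcohol 3; 2 to allylic alcohol 1.** The C12–alkyne bond is cut by Sonogashira coupling. The trisubstituted alkene geometry of 6 comes from hydroxyl-directed trans-hydroalumination and iodination of 4. The C13–C12 connection is a copper-mediated SN2 alkylation of the acetylide of 3 by 2, which avoids a (Z)-oct-2-enyl nucleophile (it would react at its γ-carbon). The (Z)-C14=C15 alkene is bought with 1.

## Roads not taken

**Alternative 1:** The most obvious cut is C7=C8 alone. The forward key step is an aldol addition of the C8 enolate of (4R)-4-hydroxy-4-[(2Z)-oct-2-en-1-yl]cyclopent-2-en-1-one A1 to the lactone enal A2, followed by dehydration and acetylation.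
- The dehydration runs through an enolate (E1cB) that keeps no memory of the aldol configuration, so the C7=C8 geometry is expected to favour (7E), with C6 away from the carbonyl.
- The C8 enolate of A1 has the C12 oxygen in the β-position, which invites elimination and forces protecting-group changes at C12.
- A1 must itself be made as a single enantiomer with its ring, so nothing is saved in steps.

The chosen plan fixes (7Z) by mechanism and builds the ring and the C6–C7 bond in the same operation.

**Alternative 2:** Cut C8–C12 by a Piancatelli rearrangement, a dearomatisation of the furfuryl alcohol A3. Acid opens A3 to a hydroxypentadienyl cation that closes by 4π conrotation, the same type of ring closure as in the allene oxide pathway of prostanoid biosynthesis. It would give the racemic hydroxycyclopentenone A4 in one step from a flat furan.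
- The cation is planar and achiral, so the C12 configuration would have to come from a torquoselective chiral acid. This is without precedent for water as the nucleophile and a primary carbinol.
- The C7=C8 problem is left untouched and falls back on the chemistry of Alternative 1 (A4 plus A2).

**Alternative 3:** Cut C8–C9 alone by intramolecular alkyne hydroacylation of the (Z)-enynal A5 with a cationic rhodium bisphosphine catalyst such as [Rh(dppe)]BF4.
- Acyl and hydrogen add cis across C8≡C7, so C6 ends trans to C9. The product is the (7E) isomer A6, which would need a non-selective photoisomerisation.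
- A5 requires the C6–C7 bond before ring closure (less convergent) and contains a sensitive (Z)-γ-acetoxy enal.

The chosen plan adds acyl and C6 cis, which gives (7Z) directly.

Key step: step 12

Assumption: Bu3SnCHBr2 is not a catalogue reagent and is taken as made in one operation from CH2Br2, LDA and Bu3SnCl; it is treated as a reagent, not as a numbered compound.

## Route

Step 1
Reactants: 1 (Z)-oct-2-en-1-ol
Product: 2 (Z)-1-bromooct-2-ene
Conditions: PBr3, pyridine (cat.), Et2O, −10 °C
Reagents that add atoms: phosphorus tribromide, BrP(Br)Br
Why: Bromination of a primary allylic alcohol through its bromophosphite (SN2 at the primary carbon); at low temperature no allylic transposition is expected and the (Z)-alkene is kept.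

Step 2
Reactants: 2 (Z)-1-bromooct-2-ene; 3 prop-2-yn-1-ol
Product: 4 (Z)-undec-5-en-2-yn-1-ol
Conditions: CuI (20 mol %), NaI (20 mol %), K2CO3, DMF, rt
Reagents that add atoms: none
Why: Copper acetylide alkylation of an allylic halide, the standard entry to skipped enynes; the free hydroxyl is tolerated, and attack at the primary carbon should give the linear 1,4-enyne with the (Z)-alkene unchanged.

Step 3
Reactants: 4 (Z)-undec-5-en-2-yn-1-ol
Product: 6 (2Z,5Z)-3-iodoundeca-2,5-dien-1-ol, via cyclic alkenylaluminate 5 (not isolated)
Conditions: NaAlH2(OCH2CH2OMe)2, THF, 0 °C to rt; EtOAc; then I2, −78 to 0 °C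
Reagents that add atoms: iodine, II
Why: Hydroxyl-directed trans-hydroalumination of a propargylic alcohol puts aluminium on C3 in the five-membered aluminate 5, and iodinolysis with retention gives the (Z)-3-iodoallylic alcohol. This fixes the trisubstituted alkene geometry that later decides C12; the isolated (Z)-alkene is inert to the hydride.

Step 4
Reactants: 6 (2Z,5Z)-3-iodoundeca-2,5-dien-1-ol; 7 ethynyl(trimethyl)silane
Product: 8 (2Z,5Z)-3-[(trimethylsilyl)ethynyl]undeca-2,5-dien-1-ol
Conditions: PdCl2(PPh3)2 (2 mol %), CuI (4 mol %), i-Pr2NH, THF, rt
Reagents that add atoms: none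
Why: Sonogashira coupling of a vinyl iodide with retention of alkene geometry; the silyl cap marks this alkyne (the future C8≡C7 arm) as different from the alkyne made in step 7.

Step 5
Reactants: 8 (2Z,5Z)-3-[(trimethylsilyl)ethynyl]undeca-2,5-dien-1-ol
Product: 9 [(2S,3R)-3-[(2Z)-oct-2-en-1-yl]-3-[(trimethylsilyl)ethynyl]oxiran-2-yl]methanol
Conditions: Ti(OiPr)4 (20 mol %), L-(+)-diethyl tartrate (25 mol %), t-BuOOH, 4 Å MS, CH2Cl2, −20 °C
Reagents that add atoms: tert-butyl hydroperoxide, CC(C)(C)OO
Why: Sharpless asymmetric epoxidation of a 3,3-disubstituted primary allylic alcohol (the geraniol and nerol substrate class). With L-(+)-tartrate the oxygen goes to the face that gives the (2S,3R)-epoxide, so the quaternary epoxide carbon (C12) is set by the reagent together with the fixed (2Z) geometry. The remote (Z)-alkene is not an allylic alcohol and is not epoxidised.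

Step 6
Reactants: 9 [(2S,3R)-3-[(2Z)-oct-2-en-1-yl]-3-[(trimethylsilyl)ethynyl]oxiran-2-yl]methanol
Product: 10 (2R,3R)-2-(chloromethyl)-3-[(2Z)-oct-2-en-1-yl]-3-[(trimethylsilyl)ethynyl]oxirane
Conditions: PPh3, CCl4, NaHCO3, 70 °C
Reagents that add atoms: carbon tetrachloride, ClC(Cl)(Cl)Cl
Why: Appel chlorination of a primary alcohol under buffered neutral conditions; neither stereocentre takes part (the descriptor at the CH carbon changes only because the priorities change).

Step 7
Reactants: 10 (2R,3R)-2-(chloromethyl)-3-[(2Z)-oct-2-en-1-yl]-3-[(trimethylsilyl)ethynyl]oxirane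
Product: 13 (3R,5Z)-1-iodo-3-[(trimethylsilyl)ethynyl]undec-5-en-1-yn-3-yl acetate, via dilithium alkynide alkoxide 11 (not isolated), via lithium iodoalkynyl alkoxide 12 (not isolated)
Conditions: n-BuLi (3.3 equiv), THF, −78 to −30 °C; I2, −78 °C; Ac2O, −78 to 0 °C
Reagents that add atoms: iodine, II; acetic anhydride, CC(=O)OC(C)=O
Why: Base-induced double elimination of a 2,3-epoxy chloride to a propargylic alcohol: epoxide opening breaks only the C–O bond of the CH carbon, so the tertiary C12–O bond and its configuration are kept and dianion 11 results. Iodine then caps the acetylide (12) and acetic anhydride the tertiary lithium alkoxide, both standard anion trappings, so the sensitive diynol need not be isolated.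

Step 8
Reactants: 13 (3R,5Z)-1-iodo-3-[(trimethylsilyl)ethynyl]undec-5-en-1-yn-3-yl acetate
Product: 14 (1Z,3S,5Z)-1-iodo-3-[(trimethylsilyl)ethynyl]undeca-1,5-dien-3-yl acetate
Conditions: 2-nitrobenzenesulfonylhydrazide, Et3N, THF/i-PrOH, rt
Reagents that add atoms: none
Why: Diimide reduction of a 1-iodoalkyne: syn transfer of two hydrogens to the most reactive unsaturation gives the (Z)-vinyl iodide, while the silylalkyne and the disubstituted alkene react much more slowly. C12 is untouched (the descriptor changes with the priorities only).

Step 9
Reactants: 14 (1Z,3S,5Z)-1-iodo-3-[(trimethylsilyl)ethynyl]undeca-1,5-dien-3-yl acetate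
Product: 15 (1Z,3S,5Z)-3-ethynyl-1-iodoundeca-1,5-dien-3-yl acetate
Conditions: Bu4NF, AcOH, THF, 0 °C
Reagents that add atoms: none
Why: Fluoride-induced protodesilylation of an alkynylsilane; the acetic acid buffer protects the tertiary acetate and the (Z)-vinyl iodide, which a basic fluoride could dehydroiodinate.

Step 10
Reactants: 16 (5R)-5-(hydroxymethyl)oxolan-2-one
Product: 17 (2R)-5-oxooxolane-2-carbaldehyde
Conditions: Dess–Martin periodinane, CH2Cl2, 0 °C to rt
Reagents that add atoms: none
Why: Dess–Martin oxidation of a primary alcohol under neutral conditions; the α-oxygenated stereocentre should hold if the aldehyde is used at once.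

Step 11
Reactants: 17 (2R)-5-oxooxolane-2-carbaldehyde
Product: 18 (5R)-5-[(E)-2-(tributylstannyl)ethenyl]oxolan-2-one
Conditions: Bu3SnCHBr2, CrCl2, LiI, THF/DMF, rt
Reagents that add atoms: (dibromomethyl)tributylstannane, CCCC[Sn](CCCC)(CCCC)C(Br)Br
Why: Takai-type olefination with a geminal dihalide: the geminal dichromium species adds to the aldehyde and eliminates to the (E)-alkenylstannane; the lactone stereocentre is not involved.

Step 12
Reactants: 15 (1Z,3S,5Z)-3-ethynyl-1-iodoundeca-1,5-dien-3-yl acetate; 18 (5R)-5-[(E)-2-(tributylstannyl)ethenyl]oxolan-2-one; 19 carbon monoxide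
Product: 22 clavulolactone III, via acylpalladium iodide 20 (not isolated), via alkenylpalladium iodide 21 (not isolated)
Conditions: Pd2(dba)3 (5 mol %), AsPh3 (40 mol %), 19 (1 atm), THF, 45 °C
Reagents that add atoms: none
Why: Proposed new method: zerovalent palladium inserts into the C10–I bond of 15 with retention, 19 inserts to give acylpalladium iodide 20, and 20 adds syn across the tethered terminal alkyne (C9 to C8, palladium to C7), which closes the cyclopentenone in the 5-exo-dig mode and gives alkenylpalladium iodide 21; transmetalation with 18 and reductive elimination then make the C6–C7 bond. The closest known reaction types are the cyclic acylpalladation of alkynes by ω-alkynyl vinyl iodides under CO, carbopalladation–Stille cascades and the carbonylative Stille coupling; new is their union on a 1-iodo-1,4-enyne with Stille termination after a single CO uptake. No stereocentre is formed: C12 is a spectator and C4 arrives unchanged in 18. The (7Z) geometry is set by mechanism, since syn addition puts palladium on C7 cis to C9 and the Stille step replaces palladium by C6 with retention; (5E) is carried in by 18 and the ring alkene is cis because the vinyl iodide is (Z). The order of events should be secured by rates: CO insertion into the first alkenylpalladium is faster than a strained 4-exo carbopalladation, ring closure is intramolecular and outruns bimolecular transmetalation, and 21 is an electron-poor β-palladated enone held as a five-membered chelate by the C9 oxygen, which should slow a second CO insertion at 1 atm while AsPh3 speeds transmetalation. The same chelate keeps palladium cis to C9 should the alkenylpalladium isomerise, and the neutral conditions spare the tertiary acetate, the lactone and the dienone.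

## Compound list

1 | (Z)-oct-2-en-1-ol | CCCCC/C=C\CO | starting material
2 | (Z)-1-bromooct-2-ene | CCCCC/C=C\CBr | intermediate
3 | prop-2-yn-1-ol | C#CCO | starting material
4 | (Z)-undec-5-en-2-yn-1-ol | CCCCC/C=C\CC#CCO | intermediate
5 | sodium 2,2-bis(2-methoxyethoxy)-3-[(2Z)-oct-2-en-1-yl]-2,5-dihydro-1,2-oxaaluminol-2-uide (cyclic alkenylaluminate) | [Na+].COCCO[Al-]1(OCCOC)OCC=C1C/C=C\CCCCC | intermediate (not isolated)
6 | (2Z,5Z)-3-iodoundeca-2,5-dien-1-ol | OC/C=C(\I)C/C=C\CCCCC | intermediate
7 | ethynyl(trimethyl)silane | C#C[Si](C)(C)C | starting material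
8 | (2Z,5Z)-3-[(trimethylsilyl)ethynyl]undeca-2,5-dien-1-ol | OC/C=C(\C#C[Si](C)(C)C)C/C=C\CCCCC | intermediate
9 | [(2S,3R)-3-[(2Z)-oct-2-en-1-yl]-3-[(trimethylsilyl)ethynyl]oxiran-2-yl]methanol | OC[C@@H]1O[C@@]1(C#C[Si](C)(C)C)C/C=C\CCCCC | intermediate
10 | (2R,3R)-2-(chloromethyl)-3-[(2Z)-oct-2-en-1-yl]-3-[(trimethylsilyl)ethynyl]oxirane | ClC[C@@H]1O[C@@]1(C#C[Si](C)(C)C)C/C=C\CCCCC | intermediate
11 | dilithium (3S,5Z)-3-[(trimethylsilyl)ethynyl]undec-5-en-1-yn-1-id-3-olate | [Li+].[Li+].[C-]#C[C@]([O-])(C#C[Si](C)(C)C)C/C=C\CCCCC | intermediate (not isolated)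
12 | lithium (3R,5Z)-1-iodo-3-[(trimethylsilyl)ethynyl]undec-5-en-1-yn-3-olate | [Li+].IC#C[C@]([O-])(C#C[Si](C)(C)C)C/C=C\CCCCC | intermediate (not isolated)
13 | (3R,5Z)-1-iodo-3-[(trimethylsilyl)ethynyl]undec-5-en-1-yn-3-yl acetate | IC#C[C@](OC(C)=O)(C#C[Si](C)(C)C)C/C=C\CCCCC | intermediate
14 | (1Z,3S,5Z)-1-iodo-3-[(trimethylsilyl)ethynyl]undeca-1,5-dien-3-yl acetate | I/C=C\[C@](OC(C)=O)(C#C[Si](C)(C)C)C/C=C\CCCCC | intermediate
15 | (1Z,3S,5Z)-3-ethynyl-1-iodoundeca-1,5-dien-3-yl acetate | I/C=C\[C@](OC(C)=O)(C#C)C/C=C\CCCCC | intermediate
16 | (5R)-5-(hydroxymethyl)oxolan-2-one | OC[C@H]1CCC(=O)O1 | starting material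
17 | (2R)-5-oxooxolane-2-carbaldehyde | O=C[C@H]1CCC(=O)O1 | intermediate
18 | (5R)-5-[(E)-2-(tributylstannyl)ethenyl]oxolan-2-one | CCCC[Sn](CCCC)(CCCC)/C=C/[C@H]1CCC(=O)O1 | intermediate
19 | carbon monoxide | [C-]#[O+] | starting material
20 | acylpalladium iodide from 15 and 19 (ancillary ligands omitted) | O=C([Pd]I)/C=C\[C@](OC(C)=O)(C#C)C/C=C\CCCCC | intermediate (not isolated)
21 | cyclised alkenylpalladium iodide, palladium on C7 cis to C9 (ancillary ligands omitted) | CCCCC/C=C\C[C@]1(OC(C)=O)C=CC(=O)/C1=C\[Pd]I | intermediate (not isolated)
22 | clavulolactone III, (5R)-5-{(1E,3Z)-3-[(5S)-5-acetoxy-5-[(2Z)-oct-2-en-1-yl]-2-oxocyclopent-3-en-1-ylidene]prop-1-en-1-yl}oxolan-2-one | CCCCC/C=C\C[C@]1(OC(C)=O)C=CC(=O)/C1=C\C=C\[C@H]1CCC(=O)O1 | target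

## Step count and least certain steps

Total step count: 12. Longest linear sequence: 10 steps (steps 1–9 and 12, from 1); the stannane branch (steps 10 and 11, from 16) has 2 steps.

**Step 12 (Proposed new method).** Three processes are the most likely to go wrong.
- A second CO may be taken up by the cyclised alkenylpalladium before transmetalation, which would place a carbonyl between C7 and C6.
- The acylpalladium may cross-couple with 18 before ring closure.
- Zerovalent palladium may ionise the tertiary propargylic acetate of 15 or the allylic lactone C–O bond, and divalent palladium may promote an acetoxy shift of the 3-acetoxy-1,4-enyne (Rautenstrauch type).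

The cause is that two insertions and one transmetalation must occur in a fixed order on one catalyst under one CO pressure. The fallback uses known reactions only, sets out from 15 and returns at 22.
1. Rh4(CO)12-catalysed silylformylation of the terminal alkyne of 15 with Me2PhSiH and CO places the formyl group on C8 and silicon on C7, cis to each other, giving the (Z)-β-silyl enal F1.
2. An intramolecular Nozaki–Hiyama–Kishi reaction (CrCl2, NiCl2 cat., DMSO) joins C10 to the aldehyde carbon C9 and gives the cyclopentenol F2 as a mixture of carbinol epimers.
3. Iododesilylation with N-iodosuccinimide proceeds with retention to the alkenyl iodide F3.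
4. Dess–Martin oxidation gives the (Z)-iodomethylidene cyclopentenone F4.
5. Stille coupling of F4 with 18 (Pd2(dba)3, AsPh3) with retention gives 22.

In this sequence the syn silylformylation fixes the C7=C8 geometry in place of the acylpalladation.

**Step 7.** The likely failures are incomplete second dehydrochlorination, attack of butyllithium at silicon or at chlorine, and incomplete acetylation of the hindered tertiary alkoxide in the presence of iodine. The cause is that three anionic events are run in one flask. The fallback sets out from 10 and returns at 13. Elimination with LDA and a proton quench gives the diynol F5. Electrophilic iodination of its free alkyne (N-iodosuccinimide, AgNO3 cat.) gives the iodoalkynol F6. Acetylation (Ac2O, DMAP, Et3N) gives 13.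

**Step 5.** The likely failures are slow epoxidation, because the alkene is conjugated with the alkyne and is electron-poor, loss of enantioselectivity to an unselective background oxidation, and opening of the tertiary propargylic epoxide by titanium alkoxides. The fallback sets out from 8 and returns at 9. Hydroxyl-directed epoxidation with VO(acac)2 and t-BuOOH gives the racemic epoxy alcohol F7. A lipase (a serine hydrolase, chosen by screening a panel of lipases for the required enantiomer preference) acylates the unwanted enantiomer with vinyl acetate to give the acetate F8 and leaves 9. This costs at most half of the material.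

**Step 11.** The likely failures are epimerisation or hydration of the α-acyloxy aldehyde 17 under the Lewis acidic chromium conditions, and protodestannylation during purification. The fallback sets out from 17 and returns at 18. Takai iodo-olefination (CHI3, CrCl2) gives the (E)-vinyl iodide F9. Pd(PPh3)4-catalysed stannylation with Bu3SnSnBu3 gives 18.

## Further compounds

F1 | step 12 | (2Z)-2-[(1Z,3S,5Z)-3-acetoxy-1-iodoundeca-1,5-dien-3-yl]-3-[dimethyl(phenyl)silyl]prop-2-enal | I/C=C\[C@](OC(C)=O)(/C(C=O)=C/[Si](C)(C)c1ccccc1)C/C=C\CCCCC
F2 | step 12 | (1S,5E)-5-{[dimethyl(phenyl)silyl]methylidene}-4-hydroxy-1-[(2Z)-oct-2-en-1-yl]cyclopent-2-en-1-yl acetate (C4 epimers, silicon cis to C4) | CCCCC/C=C\C[C@]1(OC(C)=O)C=CC(O)/C1=C\[Si](C)(C)c1ccccc1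
F3 | step 12 | (1S,5E)-4-hydroxy-5-(iodomethylidene)-1-[(2Z)-oct-2-en-1-yl]cyclopent-2-en-1-yl acetate (C4 epimers, iodine cis to C4) | CCCCC/C=C\C[C@]1(OC(C)=O)C=CC(O)/C1=C\I
F4 | step 12 | (1S,5Z)-5-(iodomethylidene)-1-[(2Z)-oct-2-en-1-yl]-4-oxocyclopent-2-en-1-yl acetate | CCCCC/C=C\C[C@]1(OC(C)=O)C=CC(=O)/C1=C\I
F5 | step 7 | (3S,5Z)-3-[(trimethylsilyl)ethynyl]undec-5-en-1-yn-3-ol | C#C[C@](O)(C#C[Si](C)(C)C)C/C=C\CCCCC
F6 | step 7 | (3R,5Z)-1-iodo-3-[(trimethylsilyl)ethynyl]undec-5-en-1-yn-3-ol | IC#C[C@](O)(C#C[Si](C)(C)C)C/C=C\CCCCC
F7 | step 5 | rac-[(2S,3R)-3-[(2Z)-oct-2-en-1-yl]-3-[(trimethylsilyl)ethynyl]oxiran-2-yl]methanol (racemate of 9) | OC[C@@H]1O[C@@]1(C#C[Si](C)(C)C)C/C=C\CCCCC.OC[C@H]1O[C@]1(C#C[Si](C)(C)C)C/C=C\CCCCC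
F8 | step 5 | [(2R,3S)-3-[(2Z)-oct-2-en-1-yl]-3-[(trimethylsilyl)ethynyl]oxiran-2-yl]methyl acetate | CC(=O)OC[C@H]1O[C@]1(C#C[Si](C)(C)C)C/C=C\CCCCC
F9 | step 11 | (5R)-5-[(E)-2-iodoethenyl]oxolan-2-one | I/C=C/[C@H]1CCC(=O)O1
A1 | alternative 1 | (4R)-4-hydroxy-4-[(2Z)-oct-2-en-1-yl]cyclopent-2-en-1-one | CCCCC/C=C\C[C@]1(O)C=CC(=O)C1
A2 | alternative 1 | (2E)-3-[(2R)-5-oxooxolan-2-yl]prop-2-enal | O=C/C=C/[C@H]1CCC(=O)O1
A3 | alternative 2 | {5-[(2Z)-oct-2-en-1-yl]furan-2-yl}methanol | OCc1ccc(C/C=C\CCCCC)o1
A4 | alternative 2 | rac-4-hydroxy-4-[(2Z)-oct-2-en-1-yl]cyclopent-2-en-1-one | CCCCC/C=C\CC1(O)C=CC(=O)C1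
A5 | alternative 3 | (2Z,4S,7E)-4-acetoxy-4-[(2Z)-oct-2-en-1-yl]-8-[(2R)-5-oxooxolan-2-yl]octa-2,7-dien-5-ynal | O=C/C=C\[C@](OC(C)=O)(C#C/C=C/[C@H]1CCC(=O)O1)C/C=C\CCCCC
A6 | alternative 3 | (5R)-5-{(1E,3E)-3-[(5S)-5-acetoxy-5-[(2Z)-oct-2-en-1-yl]-2-oxocyclopent-3-en-1-ylidene]prop-1-en-1-yl}oxolan-2-one, the (7E) isomer of 22 | CCCCC/C=C\C[C@]1(OC(C)=O)C=CC(=O)/C1=C/C=C/[C@H]1CCC(=O)O1
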